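**Retrosynthetic overview**
1. The route retraces the presumed biogenesis from a marrubiin-type 9-hydroxy-furanolabdane; the A/B decalin and six stereocentres come intact from (+)-marrubiin 1.
2. Target 12 ⇐ 16-O-methyl lactol 10: the ring-D carbonyl is revealed last (acetal → γ-lactone).
3. Ring E (19,20-δ-lactone) ⇐ C19 carboxylate + C20–Cl. The C20–Cl comes from a 6β-alkoxy-radical 1,5-H shift after opening the 19,6β-lactone, the chemical counterpart of C20 hydroxylation and relactonisation.
4. Rings C (9,13-tetrahydrofuran) and D ⇐ furan + 9α-OH in one dearomative bromo-spiroetherification (a premarrubiin-type closure triggered by furan oxidation).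
5. Ring order: A/B (purchased) → C and D together (step 1) → old γ-lactone opened (step 3) → E closed (step 5) → D oxidised (step 6).

Assumption: (+)-marrubiin (CAS 465-92-9), the crystalline bulk diterpene of white horehound sold by phytochemical suppliers, is the purchased starting material; labdane numbering is used, and the acetal/lactol carbon C16 of the intermediates is an anomeric mixture written without a descriptor.

**Step 1**
Reactants: 1 (+)-marrubiin (15,16-epoxy-9α-hydroxylabda-13(16),14-dien-19,6β-olide)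
Product: 3 (13S)-16-methoxy-9α,13:15,16-diepoxylabd-14-en-19,6β-olide, via bromo spiroether 2 (not isolated)
Conditions: NBS (1.05 equiv), (DHQ)2PHAL or (DHQD)2PHAL (10 mol %, the pseudoenantiomer that gives 13S), NaHCO3, CHCl3, −40 °C; then MeOH, −40 → 0 °C
Reagents that add atoms: N-bromosuccinimide, O=C1CCC(=O)N1Br (Br stays only in 2); methanol, CO
Why: Proposed new method: Br+ adds to the furan at C16 (the α-position flanking the side chain, as in electrophilic substitution of 3-alkylfurans) to give a C13/C15-delocalised vinylogous oxocarbenium that the tertiary 9α-OH captures 5-exo at C13 (the halonium counterpart of the acid-triggered marrubiin → premarrubiin closure), and methanolysis of the α-bromo ether then fixes C16 as an acetal; the closest known reactions are NBS Achmatowicz-type oxidative spiroketalisations of furyl alcohols and bis-cinchona-catalysed dearomative halocyclisations of benzofurans and indoles; C13 is the only lasting new stereocentre, the substrate bias is expected to be small because C9 is flanked by near-equivalent C8 and C10 branches, so the chiral halonium carrier is relied on to choose the face, and the 13S epimer (C16 on the C10 side of the new tetrahydrofuran) is purified by chromatography.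

**Step 2**
Reactants: 3 (13S)-16-methoxy-9α,13:15,16-diepoxylabd-14-en-19,6β-olide
Product: 4 (13S)-16-methoxy-9α,13:15,16-diepoxylabdan-19,6β-olide
Conditions: H2 (1 atm), 5% Rh/Al2O3, EtOAc, Et3N (1 vol %), rt
Reagents that add atoms: none
Why: Heterogeneous catalytic hydrogenation of the 1,2-disubstituted cyclic enol ether; Rh with a trace of base avoids ionisation or hydrogenolysis of the allylic spiro C13–O bond, the lactone and acetal are inert, and no stereocentre is formed.

**Step 3**
Reactants: 4 (13S)-16-methoxy-9α,13:15,16-diepoxylabdan-19,6β-olide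
Product: 6 benzyl (13S)-6β-hydroxy-16-methoxy-9α,13:15,16-diepoxylabdan-19-oate, via potassium carboxylate 5 (not isolated)
Conditions: KOH (1.1 equiv), EtOH/H2O (4:1), 80 °C; evaporate; then BnBr, DMF, rt
Reagents that add atoms: potassium hydroxide, [K+].[OH-]; benzyl bromide, BrCc1ccccc1
Why: Saponification by acyl–oxygen cleavage (C6 configuration retained, as in marrubiin → marrubic acid) followed by SN2 O-benzylation of the carboxylate in the same flask locks the hydroxy acid open; the methyl acetal and both ethers are base-stable.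

**Step 4**
Reactants: 6 benzyl (13S)-6β-hydroxy-16-methoxy-9α,13:15,16-diepoxylabdan-19-oate
Product: 8 benzyl (13S)-20-chloro-6β-hydroxy-16-methoxy-9α,13:15,16-diepoxylabdan-19-oate, via 6β-hypochlorite 7 (not isolated)
Conditions: Cl2O (0.6 equiv), CH2Cl2, −20 °C, dark; then hν (>300 nm), PhH, solid NaHCO3, 10 °C
Reagents that add atoms: dichlorine monoxide, ClOCl
Why: Barton-type hypochlorite photolysis (alkoxy-radical 1,5-hydrogen atom transfer): the axial 6β-O• abstracts H from the 1,3-diaxial C20 methyl through a six-membered transition state and C20• takes Cl from another hypochlorite in a chain, which is the 6β-OH → angular-methyl relay of steroid chemistry and the laboratory stand-in for enzymatic C20 hydroxylation; the axial C19 ester has no abstractable H and no stereocentre changes.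

**Step 5**
Reactants: 8 benzyl (13S)-20-chloro-6β-hydroxy-16-methoxy-9α,13:15,16-diepoxylabdan-19-oate
Product: 10 (13S)-6β-hydroxy-16-methoxy-9α,13:15,16-diepoxylabdan-19,20-olide, via chloro acid 9 (not isolated)
Conditions: H2 (1 atm), 10% Pd/C, EtOAc, rt; filter; then Cs2CO3 (0.55 equiv), DMF, 60 °C
Reagents that add atoms: none
Why: Hydrogenolysis of the benzyl ester (alkyl chloride and acetal untouched) followed by intramolecular SN2 (6-exo-tet) of the caesium carboxylate on the 1,3-diaxial neopentyl C20–Cl closes the 19,20-δ-lactone; because the carboxyl group is present only as its anion it cannot acylate the 6β-OH, so the marrubiin-type γ-lactone cannot re-form and the 6β-OH stays free with its configuration untouched.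

**Step 6**
Reactants: 10 (13S)-6β-hydroxy-16-methoxy-9α,13:15,16-diepoxylabdan-19,20-olide
Product: 12 (13S)-6β-hydroxy-9α,13-epoxylabdane-19,20:16,15-diolide (CNP0393616.1), via lactol 11 (not isolated)
Conditions: PPTS, acetone/H2O (4:1), rt; then TEMPO (10 mol %), PhI(OAc)2, CH2Cl2, rt
Reagents that add atoms: water, O
Why: Mild acid hydrolysis of the 2-methoxytetrahydrofuran acetal to the lactol followed by oxoammonium (TEMPO/PhI(OAc)2) oxidation, which converts lactols to lactones much faster than it oxidises the hindered axial secondary 6β-OH; the δ-lactone and the C13 spiro centre (no α-H, not epimerisable) are unaffected.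

**Compound list**
1 | (+)-marrubiin | C[C@@H]1C[C@@H]2[C@@H]3[C@](C)(CCC[C@]3(C)C(=O)O2)[C@@]1(O)CCc1ccoc1 | starting material
2 | bromo spiroether: (13S)-16-bromo-9α,13:15,16-diepoxylabd-14-en-19,6β-olide | C[C@@H]1C[C@@H]2[C@@H]3[C@](C)(CCC[C@]3(C)C(=O)O2)[C@@]14CC[C@@]1(C=COC1Br)O4 | intermediate (not isolated)
3 | (13S)-16-methoxy-9α,13:15,16-diepoxylabd-14-en-19,6β-olide | C[C@@H]1C[C@@H]2[C@@H]3[C@](C)(CCC[C@]3(C)C(=O)O2)[C@@]14CC[C@@]1(C=COC1OC)O4 | intermediate
4 | (13S)-16-methoxy-9α,13:15,16-diepoxylabdan-19,6β-olide | C[C@@H]1C[C@@H]2[C@@H]3[C@](C)(CCC[C@]3(C)C(=O)O2)[C@@]14CC[C@@]1(CCOC1OC)O4 | intermediate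
5 | potassium carboxylate: potassium (13S)-6β-hydroxy-16-methoxy-9α,13:15,16-diepoxylabdan-19-oate | C[C@@H]1C[C@@H](O)[C@@H]2[C@](C)(CCC[C@]2(C)C(=O)[O-])[C@@]13CC[C@@]1(CCOC1OC)O3.[K+] | intermediate (not isolated)
6 | benzyl (13S)-6β-hydroxy-16-methoxy-9α,13:15,16-diepoxylabdan-19-oate | C[C@@H]1C[C@@H](O)[C@@H]2[C@](C)(CCC[C@]2(C)C(=O)OCc2ccccc2)[C@@]13CC[C@@]1(CCOC1OC)O3 | intermediate
7 | 6β-hypochlorite: benzyl (13S)-6β-chlorooxy-16-methoxy-9α,13:15,16-diepoxylabdan-19-oate | C[C@@H]1C[C@@H](OCl)[C@@H]2[C@](C)(CCC[C@]2(C)C(=O)OCc2ccccc2)[C@@]13CC[C@@]1(CCOC1OC)O3 | intermediate (not isolated)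
8 | benzyl (13S)-20-chloro-6β-hydroxy-16-methoxy-9α,13:15,16-diepoxylabdan-19-oate | C[C@@H]1C[C@@H](O)[C@@H]2[C@](CCl)(CCC[C@]2(C)C(=O)OCc2ccccc2)[C@@]13CC[C@@]1(CCOC1OC)O3 | intermediate
9 | chloro acid: (13S)-20-chloro-6β-hydroxy-16-methoxy-9α,13:15,16-diepoxylabdan-19-oic acid | C[C@@H]1C[C@@H](O)[C@@H]2[C@](CCl)(CCC[C@]2(C)C(=O)O)[C@@]13CC[C@@]1(CCOC1OC)O3 | intermediate (not isolated)
10 | (13S)-6β-hydroxy-16-methoxy-9α,13:15,16-diepoxylabdan-19,20-olide | C[C@@H]1C[C@@H](O)[C@@H]2[C@]3(CCC[C@]2(C)C(=O)OC3)[C@@]12CC[C@@]1(CCOC1OC)O2 | intermediate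
11 | lactol: (13S)-6β,16-dihydroxy-9α,13:15,16-diepoxylabdan-19,20-olide | C[C@@H]1C[C@@H](O)[C@@H]2[C@]3(CCC[C@]2(C)C(=O)OC3)[C@@]12CC[C@@]1(CCOC1O)O2 | intermediate (not isolated)
12 | (13S)-6β-hydroxy-9α,13-epoxylabdane-19,20:16,15-diolide | C[C@@H]1C[C@@H](O)[C@@H]2[C@]3(CCC[C@]2(C)C(=O)OC3)[C@@]12CC[C@@]1(CCOC1=O)O2 | target

**Totals**
Total step count: 6. Longest linear sequence: 6 (fully linear from 1). C4, C5, C6, C8, C9 and C10 are carried unchanged from 1 (no bond to any of them is broken except the C20–H); C13 is created in step 1.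

**Steps most likely to fail**

Step 1. The risks are aromatic substitution (16-bromomarrubiin) or 2,5-addition instead of C13 capture, and insufficient control of C13; without the catalyst a roughly 1:1 epimer mixture is expected, and which ligand gives 13S must be found by experiment. The fallback replaces the halonium by hydroxyl-directed oxygen transfer. Setting out from 1, VO(acac)2 (5 mol %)/t-BuOOH in CH2Cl2 at 0 °C (Achmatowicz-type furan oxidation, with the vanadate ester of the 9α-OH delivering oxygen to the neighbouring C13=C16 bond) gives the spiro lactol (13S)-16-hydroxy-9α,13:15,16-diepoxylabd-14-en-19,6β-olide F1. Its C13 epimers interconvert through the ring-opened vinylogous oxocarbenium. PPTS/MeOH then equilibrates the mixture and fixes it as the methyl acetals, from which the 13S isomer is separated, and the route is rejoined at 3.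

Step 4. The risks are loss of HCl from the secondary hypochlorite (giving the 6-ketone) and unselective chain chlorination. The fallback changes the radical precursor and the trap. Setting out from 6, NOCl/pyridine at −20 °C gives the nitrite ester benzyl (13S)-16-methoxy-6β-nitrosooxy-9α,13:15,16-diepoxylabdan-19-oate F2. Pyrex-filtered photolysis in benzene containing BrCCl3 (Barton nitrite photolysis with radical exchange, a non-chain process with no ketone-forming elimination) gives benzyl (13S)-20-bromo-6β-hydroxy-16-methoxy-9α,13:15,16-diepoxylabdan-19-oate F3. Hydrogenolysis and Cs2CO3/DMF as in step 5 then pass through (13S)-20-bromo-6β-hydroxy-16-methoxy-9α,13:15,16-diepoxylabdan-19-oic acid F4 and rejoin the route at 10.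

Step 5. The risks are slow SN2 at the neopentyl chloride, with 6β,20-ether formation or an acyl shift to the 19,6β-lactone competing. The fallback takes the 6-oxygen out of play. Setting out from 8, Dess–Martin periodinane gives benzyl (13S)-20-chloro-16-methoxy-6-oxo-9α,13:15,16-diepoxylabdan-19-oate F5. H2, Pd/C and then Cs2CO3, DMF, 80 °C give, through (13S)-20-chloro-16-methoxy-6-oxo-9α,13:15,16-diepoxylabdan-19-oic acid F6, the keto lactone (13S)-16-methoxy-6-oxo-9α,13:15,16-diepoxylabdan-19,20-olide F7. NaBH4 in MeOH at −20 °C then adds hydride from the open α-face (the β-face is covered by the C19–O–C20 bridge) to restore the axial 6β-OH, coming back to the route at 10.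

**Further compounds**
F1 | step 1 | (13S)-16-hydroxy-9α,13:15,16-diepoxylabd-14-en-19,6β-olide | C[C@@H]1C[C@@H]2[C@@H]3[C@](C)(CCC[C@]3(C)C(=O)O2)[C@@]14CC[C@@]1(C=COC1O)O4
F2 | step 4 | benzyl (13S)-16-methoxy-6β-nitrosooxy-9α,13:15,16-diepoxylabdan-19-oate | C[C@@H]1C[C@@H](ON=O)[C@@H]2[C@](C)(CCC[C@]2(C)C(=O)OCc2ccccc2)[C@@]13CC[C@@]1(CCOC1OC)O3
F3 | step 4 | benzyl (13S)-20-bromo-6β-hydroxy-16-methoxy-9α,13:15,16-diepoxylabdan-19-oate | C[C@@H]1C[C@@H](O)[C@@H]2[C@](CBr)(CCC[C@]2(C)C(=O)OCc2ccccc2)[C@@]13CC[C@@]1(CCOC1OC)O3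
F4 | step 4 | (13S)-20-bromo-6β-hydroxy-16-methoxy-9α,13:15,16-diepoxylabdan-19-oic acid | C[C@@H]1C[C@@H](O)[C@@H]2[C@](CBr)(CCC[C@]2(C)C(=O)O)[C@@]13CC[C@@]1(CCOC1OC)O3
F5 | step 5 | benzyl (13S)-20-chloro-16-methoxy-6-oxo-9α,13:15,16-diepoxylabdan-19-oate | C[C@@H]1CC(=O)[C@@H]2[C@](CCl)(CCC[C@]2(C)C(=O)OCc2ccccc2)[C@@]13CC[C@@]1(CCOC1OC)O3
F6 | step 5 | (13S)-20-chloro-16-methoxy-6-oxo-9α,13:15,16-diepoxylabdan-19-oic acid | C[C@@H]1CC(=O)[C@@H]2[C@](CCl)(CCC[C@]2(C)C(=O)O)[C@@]13CC[C@@]1(CCOC1OC)O3
F7 | step 5 | (13S)-16-methoxy-6-oxo-9α,13:15,16-diepoxylabdan-19,20-olide | C[C@@H]1CC(=O)[C@@H]2[C@]3(CCC[C@]2(C)C(=O)OC3)[C@@]12CC[C@@]1(CCOC1OC)O2
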